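The route rests on one disconnection: the C3–C8 bond across the ten-membered ring. C3 and C8 lie 1,6 to each other through C4–C7, so bonding them gives a trans-fused hexalin in which ring A holds the C4=C5–C6=C7 diene and ring B carries C1, C9 and C10. The key step runs this backwards: light opens the cyclohexadiene of ring A by conrotatory six-electron electrocyclic cleavage of C3–C8, unveiling the ten-membered (E,Z,E)-triene with both trisubstituted E alkenes at once. Precursor 21 is the hexalin diene with C1–OSiEt3, C9–OSiMe2t-Bu (axial) and C10 isopropyl, made from (S)-carvone by auxiliary-controlled Robinson annulation and ring B hydroboration.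

Key step: step 14

Remark: locants C1–C10 are those of the ten-membered ring of the target (C1 tigloyloxy carbon, C3 and C7 methyl-bearing, C9 acyloxy carbon, C10 isopropyl carbon) and are kept for every bicyclic intermediate; β is the face of the C3 methyl group, α the opposite face; transient metal enolates and organoboranes are described in the Why lines and are not numbered.
Remark: the labile silyl group is placed on C1 and the robust one on C9, so that C1 is acylated before the C7–C8 epoxide exists (a free C1 hydroxyl beside that epoxide would invite transannular ether formation and acyl migration).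

Step 1
Reactants: 1 (S)-(+)-carvone
Product: 2 (2S,5S)-2-methyl-5-(prop-1-en-2-yl)cyclohexan-1-one (trans-dihydrocarvone; its C2 epimer is carried along)
Conditions: LiBH(s-Bu)3, THF, −78 °C; then H2O
Reagents that add atoms: none
Why: Conjugate (1,4) hydride reduction of a β-unsubstituted cyclohexenone by a hindered trialkylborohydride should spare the isopropenyl group and the carvone stereocentre (future C10), while the methyl-bearing carbon, formed on enolate protonation, is re-made in step 2.

Step 2
Reactants: 2 (2S,5S)-dihydrocarvone; 3 (S)-1-phenylethylamine; 4 ethyl vinyl ketone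
Product: 7 (2R,5S)-2-methyl-2-(3-oxopentyl)-5-(prop-1-en-2-yl)cyclohexan-1-one, via ketimine 5 (not isolated), via alkylated ketimine 6 (not isolated)
Conditions: 3, toluene, reflux (Dean–Stark); then 4, THF, 40 °C; then AcOH/H2O, 20 °C
Reagents that add atoms: water, O
Why: Asymmetric Michael addition of a chiral imine through its secondary enamine tautomer (first half of a Robinson annulation): the enone should add to C3 in a compact chair-like aza-ene transition state on the face remote from the phenyl group of the (S)-auxiliary, setting the quaternary centre with the chain anti and the methyl group syn to the C10 substituent (the matched pairing known for 2-methyl-5-alkenylcyclohexanone imines), before mild hydrolysis releases diketone and amine.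

Step 3
Reactants: 7 (2R,5S)-2-methyl-2-(3-oxopentyl)-5-(prop-1-en-2-yl)cyclohexan-1-one
Product: 8 (4aR,7S)-1,4a-dimethyl-7-(prop-1-en-2-yl)-4,4a,5,6,7,8-hexahydronaphthalen-2(3H)-one (the levorotatory enantiomer of α-cyperone)
Conditions: NaOMe, MeOH, 20 → 60 °C
Reagents that add atoms: none
Why: Intramolecular aldol condensation (second half of the Robinson annulation) of the ethyl ketone onto the ring carbonyl should close ring A as the C6(=O)–C7(Me)=C8 enone without touching a stereocentre.

Step 4
Reactants: 8 (4aR,7S)-α-cyperone enantiomer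
Product: 9 (4aR)-1,4a-dimethyl-7-(propan-2-yl)-4,4a,5,6-tetrahydronaphthalen-2(3H)-one (linear dienone C6(=O)–C7=C8–C9=C10)
Conditions: TsOH·H2O (cat.), toluene, 80 °C
Reagents that add atoms: none
Why: Acid-catalysed alkene isomerisation under thermodynamic control should move the isopropenyl double bond into the ring because the linearly conjugated dienone is the most stable isomer; the C10 centre is erased on purpose and rebuilt under control of C3 in step 6.

Step 5
Reactants: 9 linear dienone
Product: 10 C6 ethylene ketal with the ring B diene C8=C9–C10=C1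
Conditions: HOCH2CH2OH, TsOH (cat.), benzene, reflux (Dean–Stark)
Reagents that add atoms: ethylene glycol, OCCO
Why: Ketalisation with deconjugation (trienol formation, protonation at C7), as known for steroidal 4,6-dien-3-ones that give 5,7-diene ketals, should mask C6=O and place a homoannular diene in ring B, the C7 methine arising as an inconsequential epimer mixture.

Step 6
Reactants: 10 ring B diene ketal
Product: 11 diol ketal (1α-OH, 9α-OH, 8α-H, 10β-isopropyl)
Conditions: BH3·THF (excess), THF, 0 → 20 °C; then NaOH, H2O2, 0 °C
Reagents that add atoms: hydrogen peroxide, OO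
Why: Twofold hydroboration–oxidation of the diene should put boron on the two CH carbons C9 and C1 (C8 and C10 are fully substituted) with each syn H–B addition on the α face, away from the axial C3 methyl, which gives the trans ring fusion, C10–H α (isopropyl β) and the C1 hydroxyl α as required, the C9 hydroxyl being inverted later and C8 and C10 being further anchored thermodynamically as positions α to the C9 ketone of 13.

Step 7
Reactants: 11 diol ketal
Product: 12 1α-(tert-butyldimethylsilyloxy)-9α-ol ketal
Conditions: t-BuMe2SiCl, imidazole, DMF, 0 °C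
Reagents that add atoms: tert-butyldimethylsilyl chloride, CC(C)(C)[Si](C)(C)Cl
Why: Imidazole-mediated silylation should select the less hindered equatorial C1 hydroxyl, since the C9 hydroxyl is flanked by the ring-fusion carbon and the isopropyl-bearing carbon and is peri to the ring A substituents.

Step 8
Reactants: 12 mono-silyl ether
Product: 13 C9 ketone (1α-silyloxy, C6 ketal)
Conditions: Dess–Martin periodinane, NaHCO3, CH2Cl2, 20 °C
Reagents that add atoms: none
Why: Dess–Martin oxidation under buffered neutral conditions should give the hindered ketone without β-elimination of the C1 silyloxy group and without epimerising C8 or C10.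

Step 9
Reactants: 13 C9 ketone
Product: 15 dihydroxy ketone (1α-OH, 9β-OH, C6 ketone, 7α-methyl), via hydroxy ketal 14 (not isolated)
Conditions: NaBH4, MeOH, 0 °C; then HCl (2 M), THF, 20 °C
Reagents that add atoms: water, O
Why: Hydride reduction of a cyclohexanone whose axial approach is blocked by the syn-axial C3 methyl (as for 6-oxo-5α-steroids) should come from the α face and give the axial 9β alcohol, after which aqueous acid hydrolyses the dioxolane and the silyl ether and equilibrates C7 to the equatorial methyl epimer.

Step 10
Reactants: 15 dihydroxy ketone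
Product: 17 1α-(triethylsilyloxy)-9β-(tert-butyldimethylsilyloxy) ketone, via mono-silyl ether 16 (not isolated)
Conditions: Et3SiCl, imidazole, DMAP (cat.), CH2Cl2, −20 °C; then t-BuMe2SiOTf, 2,6-lutidine, 0 → 20 °C
Reagents that add atoms: chlorotriethylsilane, CC[Si](Cl)(CC)CC; tert-butyldimethylsilyl trifluoromethanesulfonate, CC(C)(C)[Si](C)(C)OS(=O)(=O)C(F)(F)F
Why: Sequential silylation should work because the chlorosilane reacts only with the equatorial C1 hydroxyl, whereas the axial neopentyl-like C9 hydroxyl needs the silyl triflate, so C1 ends with the acid-labile group and C9 with the robust one.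

Step 11
Reactants: 17 bis-silyl ketone
Product: 19 C4=C5 enone, via silyl enol ether 18 (not isolated)
Conditions: LiN(i-Pr)2, THF, −78 °C; Me3SiCl; then Pd(OAc)2, MeCN, 20 °C
Reagents that add atoms: none
Why: Saegusa–Ito oxidation: kinetic deprotonation at the C5 methylene (not the hindered C7 methine) gives enol ether 18, which Pd(OAc)2 (divalent palladium) should dehydrosilylate to the C4=C5 enone.

Step 12
Reactants: 19 enone
Product: 20 dienyl triflate (C4=C5–C6(OTf)=C7)
Conditions: KN(SiMe3)2, THF, −78 °C; PhNTf2, −78 → 0 °C
Reagents that add atoms: N-phenylbis(trifluoromethanesulfonimide), O=S(=O)(N(c1ccccc1)S(=O)(=O)C(F)(F)F)C(F)(F)F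
Why: Kinetic α′-deprotonation at C7, the only enolisable site because C3 is quaternary, followed by O-sulfonylation of the cross-conjugated dienolate (enol triflate formation) should give the 2-triflyloxy-1,3-diene.

Step 13
Reactants: 20 dienyl triflate
Product: 21 trans-fused hexalin diene (C4=C5–C6=C7; C1–OSiEt3 α, C9–OSiMe2t-Bu β, C10 isopropyl β)
Conditions: Pd(OAc)2 (cat.), PPh3, HCO2H, Bu3N, DMF, 50 °C
Reagents that add atoms: none
Why: Palladium-catalysed formate reduction of an enol triflate (oxidative addition to zerovalent palladium, formate exchange, decarboxylation, reductive elimination) should replace the triflate by hydrogen without moving the diene.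

Step 14
Reactants: 21 trans-fused hexalin diene
Product: 22 (3E,5Z,7E)-cyclodeca-3,5,7-triene (C1–OSiEt3, C9–OSiMe2t-Bu, C10 isopropyl)
Conditions: hν (254 nm, low-pressure Hg lamp, quartz), degassed pentane, −78 °C, stopped at partial conversion, recovered 21 recycled
Reagents that add atoms: none
Why: Excitation of the s-cis diene C4=C5–C6=C7 (expected to absorb near 265 nm) triggers a six-electron electrocyclic ring opening that is conrotatory in the excited state and cleaves the doubly allylic C3–C8 bond. The closest known reaction is the photochemical opening of trans-fused hexalin 1,3-dienes to (E,Z,E)-cyclodeca-1,3,5-trienes, the same event as the provitamin D to previtamin D conversion. The ten-membered ring arises by fragmentation of the decalin rather than by a bond-forming closure, and no stereocentre is created, C1, C9 and C10 being carried over unchanged. The selectivity needed is the E,Z,E geometry: the trans fusion holds the ring B bonds C3–C2 and C8–C9 on opposite faces of ring A, so the only conrotation open to the ring turns both outward and should give C3=C4 and C7=C8 as E alkenes around the Z C5=C6 bond. Relief of the syn-diaxial contact between the C3 methyl and the C9 silyloxy group favours opening, and −78 °C with partial conversion suppresses thermal disrotatory reclosure to the cis-fused diene and secondary photolysis of 22.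

Step 15
Reactants: 22 (3E,5Z,7E)-triene
Product: 23 (3E,7E)-cyclodeca-3,7-diene (C1–OSiEt3, C9–OSiMe2t-Bu)
Conditions: KO2CN=NCO2K, AcOH, MeOH/pentane, −40 → −20 °C (cold photolysate used directly)
Reagents that add atoms: none
Why: Diimide reduction (concerted syn transfer of H2 from diimide made in the flask) discriminates by substitution and should reduce the cis-disubstituted C5=C6 bond faster than the two trisubstituted alkenes, while the low temperature outruns electrocyclic reclosure and leaves a 1,5-diene that is kept below 40 °C to avoid Cope rearrangement.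

Step 16
Reactants: 23 (3E,7E)-diene
Product: 24 C1 alcohol (C9–OSiMe2t-Bu retained)
Conditions: PPTS (cat.), MeOH/CH2Cl2, 0 °C
Reagents that add atoms: none
Why: Acid-catalysed methanolysis (selective desilylation) should cleave the secondary triethylsilyl ether far faster than the hindered allylic tert-butyldimethylsilyl ether, and PPTS at 0 °C is too weak to start transannular cyclisation of the 1,5-diene.

Step 17
Reactants: 24 C1 alcohol
Product: 25 C1 tiglate (C9–OSiMe2t-Bu)
Conditions: (E)-2-methylbut-2-enoyl chloride, Et3N, DMAP, CH2Cl2, 0 → 20 °C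
Reagents that add atoms: tigloyl chloride, C/C=C(\C)C(Cl)=O
Why: DMAP-catalysed acylation through the acylpyridinium should esterify the C1 alcohol with the geometrically stable (E)-acid chloride before any epoxide is present.

Step 18
Reactants: 25 C1 tiglate
Product: 26 allylic C9 alcohol
Conditions: Bu4NF, AcOH, THF, 20 °C
Reagents that add atoms: none
Why: Fluoride-mediated desilylation, buffered with acetic acid so that no free C9 alkoxide can take up the C1 tigloyl group by 1,3-acyl migration, should free the allylic alcohol.

Step 19
Reactants: 26 allylic C9 alcohol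
Product: 27 C7–C8 epoxy C9 alcohol (epoxide configured as in the target)
Conditions: VO(acac)2 (cat.), t-BuOOH, CH2Cl2, 0 °C
Reagents that add atoms: tert-butyl hydroperoxide, CC(C)(C)OO
Why: Hydroxyl-directed epoxidation (vanadium alkoxide–peroxide delivery) is chemoselective for the allylic C7=C8 bond over C3=C4 and the tiglate, and because the C7 methyl is cis to C9, allylic 1,3-strain puts C9–H in the alkene plane with the hydroxyl on the outer face and C10 inside the ring, so oxygen should be delivered to the exposed face and give the threo epoxy alcohol of the target.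

Step 20
Reactants: 28 (R)-4-benzyl-3-propanoyl-1,3-oxazolidin-2-one; 29 acetaldehyde
Product: 30 (R)-4-benzyl-3-[(2R,3S)-3-hydroxy-2-methylbutanoyl]-1,3-oxazolidin-2-one
Conditions: Bu2BOTf, i-Pr2NEt, CH2Cl2, −78 → 0 °C; then pH 7 buffer, MeOH, H2O2
Reagents that add atoms: none
Why: Evans syn-aldol reaction: the Z boron enolate should add to acetaldehyde through a closed chair transition state with the auxiliary carbonyl dipole opposed, which gives the (2R,3S) syn adduct from the (R)-benzyl imide.

Step 21
Reactants: 30 aldol adduct
Product: 31 triethylsilyl ether of 30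
Conditions: Et3SiCl, imidazole, DMF, 0 °C
Reagents that add atoms: chlorotriethylsilane, CC[Si](Cl)(CC)CC
Why: Routine silylation of the secondary alcohol blocks retro-aldol cleavage and self-acylation in the steps that follow.

Step 22
Reactants: 31 silylated aldol adduct
Product: 32 (2R,3S)-2-methyl-3-(triethylsilyloxy)butanoic acid
Conditions: LiOH, H2O2, THF/H2O, 0 °C; then Na2SO3; then HCl to pH 4
Reagents that add atoms: hydrogen peroxide, OO
Why: Hydroperoxide-mediated removal of the oxazolidinone auxiliary should attack the exocyclic carbonyl selectively and leave the α-centre unepimerised, sulfite reducing the peracid to the acid.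

Step 23
Reactants: 27 epoxy alcohol; 32 side-chain acid
Product: 34 silyl-protected diester, via mixed anhydride 33 (not isolated)
Conditions: 32, 2,4,6-Cl3C6H2COCl, Et3N, THF, 20 °C; then 27, DMAP, toluene, 20 → 35 °C
Reagents that add atoms: none
Why: Yamaguchi esterification: DMAP attacks the less hindered aliphatic carbonyl of anhydride 33 and the acylpyridinium should acylate the hindered C9 alcohol under basic conditions that leave the epoxide and the α-centre of the acid intact.

Step 24
Reactants: 34 silyl-protected diester
Product: 35 target CNP0159364.1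
Conditions: Bu4NF, AcOH, THF, 0 °C
Reagents that add atoms: none
Why: Buffered fluoride desilylation should remove the secondary triethylsilyl ether under near-neutral conditions that avoid acid-triggered transannular opening of the epoxide by C3=C4 and any acyl migration.

Compound list
1 | (S)-(+)-carvone, (5S)-2-methyl-5-(prop-1-en-2-yl)cyclohex-2-en-1-one | CC1=CC[C@@H](CC1=O)C(C)=C | starting material
2 | (2S,5S)-2-methyl-5-(prop-1-en-2-yl)cyclohexan-1-one (trans-dihydrocarvone; C2 epimer carried along) | C[C@H]1CC[C@@H](CC1=O)C(C)=C | intermediate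
3 | (S)-1-phenylethylamine | C[C@H](N)c1ccccc1 | starting material
4 | ethyl vinyl ketone (pent-1-en-3-one) | CCC(=O)C=C | starting material
5 | ketimine, (1S)-N-[(5S)-2-methyl-5-(prop-1-en-2-yl)cyclohexylidene]-1-phenylethan-1-amine (C2 mobile through the enamine) | CC1CC[C@@H](CC1=N[C@@H](C)c1ccccc1)C(C)=C | intermediate (not isolated)
6 | alkylated ketimine, (1S)-N-[(2R,5S)-2-methyl-2-(3-oxopentyl)-5-(prop-1-en-2-yl)cyclohexylidene]-1-phenylethan-1-amine | CCC(=O)CC[C@@]1(C)CC[C@@H](CC1=N[C@@H](C)c2ccccc2)C(C)=C | intermediate (not isolated)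
7 | (2R,5S)-2-methyl-2-(3-oxopentyl)-5-(prop-1-en-2-yl)cyclohexan-1-one | CCC(=O)CC[C@@]1(C)CC[C@@H](CC1=O)C(C)=C | intermediate
8 | (4aR,7S)-1,4a-dimethyl-7-(prop-1-en-2-yl)-4,4a,5,6,7,8-hexahydronaphthalen-2(3H)-one (levorotatory enantiomer of α-cyperone) | C1C[C@]2(C)CCC(=O)C(C)=C2C[C@H]1C(C)=C | intermediate
9 | (4aR)-1,4a-dimethyl-7-(propan-2-yl)-4,4a,5,6-tetrahydronaphthalen-2(3H)-one (linear dienone, C7=C8 and C9=C10) | C1C[C@]2(C)CCC(=O)C(C)=C2C=C1C(C)C | intermediate
10 | C6 ethylene ketal of the ring B diene (C8=C9 and C10=C1; C3 methyl β; C7 methine as epimer mixture) | C1[C@]2(C)CCC3(OCCO3)C(C)C2=CC(C(C)C)=C1 | intermediate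
11 | trans-decalin diol ketal: 1α-OH, 9α-OH, 8α-H, 3β-methyl, 10β-isopropyl, C6 ethylene ketal, C7 epimers | O[C@@H]1C[C@]2(C)CCC3(OCCO3)C(C)[C@H]2[C@H](O)[C@H]1C(C)C | intermediate
12 | 1α-(tert-butyldimethylsilyloxy) 9α-ol ketal (otherwise as 11) | CC(C)(C)[Si](C)(C)O[C@@H]1C[C@]2(C)CCC3(OCCO3)C(C)[C@H]2[C@H](O)[C@H]1C(C)C | intermediate
13 | C9 ketone: 1α-silyloxy, 8α-H, 10β-isopropyl, C6 ethylene ketal | CC(C)(C)[Si](C)(C)O[C@@H]1C[C@]2(C)CCC3(OCCO3)C(C)[C@H]2C(=O)[C@H]1C(C)C | intermediate
14 | hydroxy ketal: 9β-OH (axial), 1α-silyloxy, C6 ethylene ketal | CC(C)(C)[Si](C)(C)O[C@@H]1C[C@]2(C)CCC3(OCCO3)C(C)[C@H]2[C@@H](O)[C@H]1C(C)C | intermediate (not isolated)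
15 | dihydroxy ketone: trans-decal-6-one, 1α-OH, 9β-OH, 3β-methyl, 7α-methyl (equatorial), 8α-H, 10β-isopropyl | O[C@@H]1C[C@]2(C)CCC(=O)[C@H](C)[C@H]2[C@@H](O)[C@H]1C(C)C | intermediate
16 | mono-silyl ether: 1α-(triethylsilyloxy), 9β-OH, C6 ketone | CC[Si](CC)(CC)O[C@@H]1C[C@]2(C)CCC(=O)[C@H](C)[C@H]2[C@@H](O)[C@H]1C(C)C | intermediate (not isolated)
17 | bis-silyl ketone: 1α-(triethylsilyloxy), 9β-(tert-butyldimethylsilyloxy), C6 ketone | CC[Si](CC)(CC)O[C@@H]1C[C@]2(C)CCC(=O)[C@H](C)[C@H]2[C@@H](O[Si](C)(C)C(C)(C)C)[C@H]1C(C)C | intermediate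
18 | silyl enol ether of 17: C5=C6(OSiMe3) | CC[Si](CC)(CC)O[C@@H]1C[C@]2(C)CC=C(O[Si](C)(C)C)[C@H](C)[C@H]2[C@@H](O[Si](C)(C)C(C)(C)C)[C@H]1C(C)C | intermediate (not isolated)
19 | enone: C4=C5–C6(=O), 7α-methyl, silyl ethers as in 17 | CC[Si](CC)(CC)O[C@@H]1C[C@]2(C)C=CC(=O)[C@H](C)[C@H]2[C@@H](O[Si](C)(C)C(C)(C)C)[C@H]1C(C)C | intermediate
20 | dienyl triflate: C4=C5–C6(OSO2CF3)=C7(Me) | CC[Si](CC)(CC)O[C@@H]1C[C@]2(C)C=CC(OS(=O)(=O)C(F)(F)F)=C(C)[C@H]2[C@@H](O[Si](C)(C)C(C)(C)C)[C@H]1C(C)C | intermediate
21 | trans-fused hexalin diene: C4=C5–C6=C7(Me), 3β-methyl, 8α-H, 1α-OSiEt3, 9β-OSiMe2t-Bu, 10β-isopropyl | CC[Si](CC)(CC)O[C@@H]1C[C@]2(C)C=CC=C(C)[C@H]2[C@@H](O[Si](C)(C)C(C)(C)C)[C@H]1C(C)C | intermediate (key-step precursor)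
22 | (3E,5Z,7E)-3,7-dimethyl-10-isopropylcyclodeca-3,5,7-triene with C1–OSiEt3 and C9–OSiMe2t-Bu, C1, C9, C10 as in the target | CC[Si](CC)(CC)O[C@@H]1C/C(C)=C/C=C\C(C)=C\[C@@H](O[Si](C)(C)C(C)(C)C)[C@H]1C(C)C | intermediate (key-step product)
23 | (3E,7E)-cyclodeca-3,7-diene with C1–OSiEt3 and C9–OSiMe2t-Bu | CC[Si](CC)(CC)O[C@@H]1C/C(C)=C/CC/C(C)=C/[C@@H](O[Si](C)(C)C(C)(C)C)[C@H]1C(C)C | intermediate
24 | (3E,7E)-diene C1 alcohol, C9–OSiMe2t-Bu | O[C@@H]1C/C(C)=C/CC/C(C)=C/[C@@H](O[Si](C)(C)C(C)(C)C)[C@H]1C(C)C | intermediate
25 | (3E,7E)-diene C1 (E)-2-methylbut-2-enoate, C9–OSiMe2t-Bu | C/C=C(\C)C(=O)O[C@@H]1C/C(C)=C/CC/C(C)=C/[C@@H](O[Si](C)(C)C(C)(C)C)[C@H]1C(C)C | intermediate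
26 | (3E,7E)-diene C1 tiglate, free C9 alcohol | C/C=C(\C)C(=O)O[C@@H]1C/C(C)=C/CC/C(C)=C/[C@@H](O)[C@H]1C(C)C | intermediate
27 | C7–C8 epoxide, C9 alcohol, C1 tiglate, (3E)-alkene; all centres as in the target | C/C=C(\C)C(=O)O[C@@H]1C/C(C)=C/CC[C@@]2(C)O[C@@H]2[C@@H](O)[C@H]1C(C)C | intermediate
28 | (R)-4-benzyl-3-propanoyl-1,3-oxazolidin-2-one | CCC(=O)N1[C@H](Cc2ccccc2)COC1=O | starting material
29 | acetaldehyde | CC=O | starting material
30 | (R)-4-benzyl-3-[(2R,3S)-3-hydroxy-2-methylbutanoyl]-1,3-oxazolidin-2-one | O=C(N1[C@H](Cc2ccccc2)COC1=O)[C@H](C)[C@H](C)O | intermediate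
31 | (R)-4-benzyl-3-[(2R,3S)-2-methyl-3-(triethylsilyloxy)butanoyl]-1,3-oxazolidin-2-one | O=C(N1[C@H](Cc2ccccc2)COC1=O)[C@H](C)[C@H](C)O[Si](CC)(CC)CC | intermediate
32 | (2R,3S)-2-methyl-3-(triethylsilyloxy)butanoic acid | OC(=O)[C@H](C)[C@H](C)O[Si](CC)(CC)CC | intermediate
33 | mixed anhydride of 32 with 2,4,6-trichlorobenzoic acid | O=C(OC(=O)[C@H](C)[C@H](C)O[Si](CC)(CC)CC)c1c(Cl)cc(Cl)cc1Cl | intermediate (not isolated)
34 | target with the side-chain hydroxyl as its triethylsilyl ether | C/C=C(\C)C(=O)O[C@@H]1C/C(C)=C/CC[C@@]2(C)O[C@@H]2[C@@H](OC(=O)[C@H](C)[C@H](C)O[Si](CC)(CC)CC)[C@H]1C(C)C | intermediate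
35 | CNP0159364.1: C1 tiglate, C9 (2R,3S)-3-hydroxy-2-methylbutanoate, C7–C8 epoxide, (3E)-alkene, C10 isopropyl | C/C=C(\C)C(=O)O[C@@H]1C/C(C)=C/CC[C@@]2(C)O[C@@H]2[C@@H](OC(=O)[C@H](C)[C@H](C)O)[C@H]1C(C)C | target

Total step count: 24 (21 on the main line, 3 for the side-chain acid).
Longest linear sequence: 21 steps (steps 1–19, 23 and 24) from (S)-carvone.

Steps most likely to fail

Step 14. The irradiation may settle into a photostationary mixture poor in triene, and longer exposure lets the triene itself absorb and drift into secondary photoisomerisation, while any warming recloses it. The fallback changes the process from a batch photoequilibrium to one that is drained continuously. It sets out from 21, which is irradiated in a cold closed flow loop whose return line passes through a bed of AgNO3 on silica. By analogy with the preparative photoisomerisation of trans-cycloalkenes and with the silver nitrate adducts of E,E-germacradienes, the strained triene should be held there as the silver nitrate complex of 22 F5 while unreacted 21 goes back to the lamp. Cold elution with NH3 in MeOH then releases the triene, and the route is rejoined at 22.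

Step 15. Diimide may be generated too slowly in the cold, so that thermal reclosure competes, and the strained trisubstituted E alkenes may be attacked as well. The fallback replaces pericyclic transfer hydrogenation by heterogeneous catalytic hydrogenation. It sets out from 22 in its cold photolysate, which is stirred under H2 over Raney Ni in MeOH/pentane at −20 °C, the low-temperature tactic that has precedent for exactly this kind of triene, and it comes back at 23. No new compound is formed (F0).

Step 6. The first-formed allylic borane may undergo 1,3-boron shifts and the second addition may lose facial control, giving diol mixtures that also burden the steric discrimination of step 7. The fallback installs the two oxygens one at a time and bypasses 11 and 12. It sets out from 10: one equivalent of BH3·THF followed by NaOH/H2O2 should give the allylic alcohol F1 (C9–OH α, C8–H α, C10=C1 retained), as 5,7-diene steroids give 7-en-6-ols. MnO2 then gives the enone F2. Copper-catalysed conjugate borylation (B2pin2, CuCl, NaOt-Bu, MeOH, THF) should add boron to C1 from the α face, with C10 settling to the equatorial isopropyl epimer next to the ketone, to give the β-boryl ketone F3. NaBO3·4H2O oxidises it with retention to the β-hydroxy ketone F4, and t-BuMe2SiCl/imidazole returns the route at 13.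

Further compounds
F1 | step 6 | allylic alcohol ketal: 9α-OH, 8α-H, C10=C1, C6 ethylene ketal | C1[C@]2(C)CCC3(OCCO3)C(C)[C@H]2[C@H](O)C(C(C)C)=C1
F2 | step 6 | enone ketal: C9(=O)–C10=C1, 8α-H, C6 ethylene ketal | C1[C@]2(C)CCC3(OCCO3)C(C)[C@H]2C(=O)C(C(C)C)=C1
F3 | step 6 | β-boryl ketone: 1α-(pinacolatoboryl), C9 ketone, 10β-isopropyl, C6 ethylene ketal | CC1(C)OB(OC1(C)C)[C@@H]2C[C@]3(C)CCC4(OCCO4)C(C)[C@H]3C(=O)[C@H]2C(C)C
F4 | step 6 | β-hydroxy ketone: 1α-OH, C9 ketone, 10β-isopropyl, C6 ethylene ketal | O[C@@H]1C[C@]2(C)CCC3(OCCO3)C(C)[C@H]2C(=O)[C@H]1C(C)C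
F5 | step 14 | silver nitrate complex of triene 22 | CC[Si](CC)(CC)O[C@@H]1C/C(C)=C/C=C\C(C)=C\[C@@H](O[Si](C)(C)C(C)(C)C)[C@H]1C(C)C.[Ag+].[O-][N+]([O-])=O
F0 | step 15 | none | none
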